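**Retrosynthetic overview**
1. Target 8 ⇐ formolysis of (13S)-labdane-3β,8α,15-triol 5: two formate C–O bonds are made and the C8 carbinol is dehydrated to the 7-ene.
2. 5 ⇐ catalyst-controlled asymmetric hydrogenation of the E-allylic alcohol 4, which sets C13.
3. 4 ⇐ 1,3-hydroxyl transposition (C13–O to C15–O) of 3β-hydroxysclareol 2; this is the proposed new step.
4. 2 ⇐ enzymatic C3–H hydroxylation of sclareol 1, the key C3–O bond.
5. No ring is formed and no C–C bond is made: rings A and B with C5, C9 and C10 are bought intact in sclareol.

Assumption: the SMILES is read as (3S,5R,9S,10R,13S), i.e. (13S)-labd-7-ene-3β,15-diyl diformate of the normal labdane series (5α-H, 9α-H, 10β-CH3); labdane numbering and α/β descriptors are used throughout.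

**Step 1**
Reactants: 1 sclareol, (13R)-labd-14-ene-8α,13-diol
Product: 2 3β-hydroxysclareol, (13R)-labd-14-ene-3β,8α,13-triol
Conditions: cytochrome P450 BM3 (CYP102A1) variant evolved for ring A C3-hydroxylation of sclareol-type terpenoids (E. coli lysate), NADP+ (cat.), NADP-dependent alcohol dehydrogenase, i-PrOH (5% v/v), air, K2HPO4/KH2PO4 buffer pH 8.0, 25 °C, 20 h
Reagents that add atoms: dioxygen, O=O
Why: Enzymatic C–H hydroxylation by the P450 oxygen-rebound mechanism, known for sclareol itself: the polar side chain sits at the mouth of the substrate channel so that ring A reaches the heme iron-oxo unit, which abstracts the equatorial 3β-hydrogen next to the gem-dimethyl group and returns OH to the same face, setting C3 as 3β (S) with retention while the alkene and both tertiary alcohols are untouched.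

**Step 2**
Reactants: 2 3β-hydroxysclareol
Product: 4 (13E)-labd-13-ene-3β,8α,15-triol, via bis-silyl ether 3 (not isolated)
Conditions: O3ReOSiPh3 (3 mol%), BSA (3 equiv), Et2O, −40 → 0 °C; then K2CO3 (cat.), MeOH, 23 °C; minor 13Z isomer removed on AgNO3-impregnated silica gel
Reagents that add atoms: none
Why: Proposed new method: a silylation-driven oxo-rhenium 1,3-hydroxyl transposition on an unprotected polyol, in which the allylic 13-OH exchanges onto heptavalent rhenium to give an allyl perrhenate, a chair-like [3,3]-sigmatropic shift moves the oxygen from C13 to C15 and forms the C13=C14 bond with the larger C12 chain pseudo-equatorial (E favoured, about 3:1 expected), BSA silylates the new primary hydroxyl (and the secondary C3 hydroxyl) but not the tertiary ones and so pulls the otherwise tertiary-favoured equilibrium forward, and the low temperature and non-acidic medium suppress ionisation to the allyl cation that the 8α-OH would trap as a manoyl-oxide-type ether; the closest known reaction is the triphenylsilyl perrhenate-catalysed allylic alcohol transposition of simple mono-alcohols with BSA trapping, which to my knowledge has not been shown on a tertiary vinyl carbinol carrying a free, cyclisation-prone tertiary hydroxyl.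

**Step 3**
Reactants: 4 (13E)-labd-13-ene-3β,8α,15-triol
Product: 5 (13S)-labdane-3β,8α,15-triol
Conditions: Ru(OAc)2[(R)-BINAP] (0.5 mol%), H2 (100 atm), MeOH, 25 °C, 24 h
Reagents that add atoms: none
Why: Noyori asymmetric hydrogenation of an allylic alcohol: the divalent ruthenium centre binds the C15 hydroxyl and reduces only the C13=C14 bond, and the (R)-BINAP complex converts a geraniol-type E-allylic alcohol into the (S)-configured product (as geraniol gives (S)-citronellol), so C13 is set as S by the catalyst independently of the distant decalin.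

**Step 4**
Reactants: 5 (13S)-labdane-3β,8α,15-triol; 6 formic acid
Product: 8 (13S)-labd-7-ene-3β,15-diyl diformate, via hydroxy diformate 7 (not isolated)
Conditions: HCO2H (98%, as solvent), 50 °C, 4 h; chromatography on AgNO3-impregnated silica gel
Reagents that add atoms: formic acid, O=CO
Why: Formolysis (Fischer formylation plus E1 dehydration): neat formic acid esterifies the primary and the secondary hydroxyl and ionises the tertiary 8α-carbinol, and the C8 cation loses the axial 7α-hydrogen to give the trisubstituted 7-ene, into which the exocyclic isomer is funnelled by reprotonation while the strained tetrasubstituted 8(9)-ene is expected to stay minor and is removed on AgNO3-silica; no stereocentre is created or touched.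

**Compound list**
1 | sclareol, (13R)-labd-14-ene-8α,13-diol | C[C@@]1(O)CC[C@H]2C(C)(C)CCC[C@]2(C)[C@H]1CC[C@@](C)(O)C=C | starting material
2 | 3β-hydroxysclareol, (13R)-labd-14-ene-3β,8α,13-triol | C[C@@]1(O)CC[C@H]2C(C)(C)[C@@H](O)CC[C@]2(C)[C@H]1CC[C@@](C)(O)C=C | intermediate
3 | (13E)-3β,15-bis(trimethylsilyloxy)labd-13-en-8α-ol | C[C@@]1(O)CC[C@H]2C(C)(C)[C@@H](O[Si](C)(C)C)CC[C@]2(C)[C@H]1CC/C(C)=C/CO[Si](C)(C)C | intermediate
4 | (13E)-labd-13-ene-3β,8α,15-triol | C[C@@]1(O)CC[C@H]2C(C)(C)[C@@H](O)CC[C@]2(C)[C@H]1CC/C(C)=C/CO | intermediate
5 | (13S)-labdane-3β,8α,15-triol | C[C@@]1(O)CC[C@H]2C(C)(C)[C@@H](O)CC[C@]2(C)[C@H]1CC[C@H](C)CCO | intermediate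
6 | formic acid | O=CO | starting material
7 | (13S)-8α-hydroxylabdane-3β,15-diyl diformate | C[C@@]1(O)CC[C@H]2C(C)(C)[C@@H](OC=O)CC[C@]2(C)[C@H]1CC[C@H](C)CCOC=O | intermediate
8 | (13S)-labd-7-ene-3β,15-diyl diformate (CNP0137609.1) | CC1=CC[C@H]2C(C)(C)[C@@H](OC=O)CC[C@]2(C)[C@H]1CC[C@H](C)CCOC=O | target

**Total step count:** 4
**Longest linear sequence:** 4 steps (1 → 2 → 4 → 5 → 8)

**Three steps most likely to fail**

Step 2 (the proposed new transposition). The risks are ionisation with capture by the 8α-OH to give an 8,13-ether, a poor E/Z ratio, and incomplete pull of the equilibrium. The fallback uses known chemistry and sets out from 2. Exhaustive acetylation (AcCl, N,N-dimethylaniline, CH2Cl2) gives (13R)-labd-14-ene-3β,8α,13-triyl triacetate F1. The [3,3] acetate shift catalysed by divalent palladium (PdCl2(MeCN)2, 5 mol%, THF, 23 °C) then gives (13E)-labd-13-ene-3β,8α,15-triyl triacetate F2, from which the minor 13Z isomer is removed. Reduction of all three esters with LiAlH4 in THF comes back to the route at 4.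

Step 4 (one-pot formolysis). The risks are the 7-ene to 8(9)-ene ratio, which I have not verified for this substrate, and possible backbone rearrangement of the C8 cation on long heating. The fallback separates esterification from elimination and sets out from 5. Acetic formic anhydride (from HCO2H and Ac2O) with pyridine at 0 °C formylates only the primary and secondary hydroxyls and gives 7, which is isolated this time. POCl3 in pyridine then eliminates by an E2 path. Because the equatorial 8α leaving group has no antiperiplanar ring hydrogen, elimination goes into the methyl group and gives mainly (13S)-labd-8(17)-ene-3β,15-diyl diformate F5. Catalytic HI in benzene at 23 °C moves the exocyclic double bond into the ring and comes back to the route at 8.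

Step 3 (C13 stereocentre). The configuration at C13 is only as good as the E purity of 4 and the catalyst control, and C13 epimers would be very hard to separate. The fallback sets out from 4 and tolerates E/Z mixtures. MnO2 in CH2Cl2 oxidises only the allylic alcohol to (13E)-3β,8α-dihydroxylabd-13-en-15-al F3. Organocatalytic transfer hydrogenation follows, with Hantzsch ester and the morpholinium salt of (S)-TRIP in dioxane at 50 °C. TRIP is 3,3'-bis(2,4,6-triisopropylphenyl)-1,1'-binaphthyl-2,2'-diyl hydrogen phosphate, and the (S) antipode is chosen as the opposite of the one recalled to give (R)-citronellal from citral. The iminium ions equilibrate between E and Z, so the reduction is enantioconvergent and gives (13S)-3β,8α-dihydroxylabdan-15-al F4. NaBH4 in MeOH comes back to the route at 5.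

**Further compounds**
F1 | step 2 | (13R)-labd-14-ene-3β,8α,13-triyl triacetate | C[C@@]1(OC(C)=O)CC[C@H]2C(C)(C)[C@@H](OC(C)=O)CC[C@]2(C)[C@H]1CC[C@@](C)(OC(C)=O)C=C
F2 | step 2 | (13E)-labd-13-ene-3β,8α,15-triyl triacetate | C[C@@]1(OC(C)=O)CC[C@H]2C(C)(C)[C@@H](OC(C)=O)CC[C@]2(C)[C@H]1CC/C(C)=C/COC(C)=O
F3 | step 3 | (13E)-3β,8α-dihydroxylabd-13-en-15-al | C[C@@]1(O)CC[C@H]2C(C)(C)[C@@H](O)CC[C@]2(C)[C@H]1CC/C(C)=C/C=O
F4 | step 3 | (13S)-3β,8α-dihydroxylabdan-15-al | C[C@@]1(O)CC[C@H]2C(C)(C)[C@@H](O)CC[C@]2(C)[C@H]1CC[C@H](C)CC=O
F5 | step 4 | (13S)-labd-8(17)-ene-3β,15-diyl diformate | C=C1CC[C@H]2C(C)(C)[C@@H](OC=O)CC[C@]2(C)[C@H]1CC[C@H](C)CCOC=O
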